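**Plan**

- Numbering used throughout: seven-membered ring C1(=CH2)–C2–C3(O-vanilloyl)–C4(H)–C5(CH3)–C9–C10(OH), five-membered ring C4–C5–C6–C7–C8(OH)(iPr). The oxygen on C3, directly beside the C4–C5 fusion bond, is read as the ketone left behind by a 1,2-shift of C5 from C3 to C4.
- Retrosynthesis: cut the C3–O acyl bond and the C1=CH2 bond (from a C10 ketone); cut C4–C5 and rejoin C3–C5 to reach a cis-decalin with C3–OH and C4–OMs; cut C8–iPr; finally cut C3=C4 and C5–C6 (Robinson annulation).
- Forward: ring B is the starting cyclohexanone; ring A is annulated onto it, then oxygenated at C3, C4 and C8; one semipinacol shift contracts ring A to the cyclopentane and expands ring B to the cycloheptane.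
- Stereochemistry: C5 comes from a chiral-imine Michael addition. The enone epoxide cis to the C5 methyl relays to C8 (Grignard addition anti to the epoxide), to C4–OH (retained) and to C3–OH (hydroxyl-directed epoxidation, hydride opening).
- C4–H arises by inversion in the shift, C3–OH by hydride delivery from the C8 hydroxyl, and C10–OH by catalyst-controlled reduction of the methylene ketone.

Key step: step 10

Assumption: the remote dioxolane is taken not to change the sense of induction of the 1-phenylethylamine-mediated Michael addition, so the (R)-amine should give the (R)-diketone 6. β denotes the face of the C5 methyl group; in the decalins ring A is C3–C4–C8–C7–C6–C5 and ring B is C3–C2–C1–C10–C9–C5.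

**Step 1**
Reactants: 1 7-methyl-1,4-dioxaspiro[4.5]decan-8-one (racemic); 2 (R)-1-phenylethylamine; 3 methyl vinyl ketone
Product: 6 (7R)-7-methyl-7-(3-oxobutyl)-1,4-dioxaspiro[4.5]decan-8-one, via imine 4 (not isolated), via Michael-adduct imine 5 (not isolated)
Conditions: 2, TsOH (cat.), toluene, reflux with azeotropic removal of water; 3, THF, rt; then 10% aq AcOH, rt
Reagents that add atoms: water, O
Why: The imine reacts through its more substituted secondary enamine tautomer in an aza-ene-like Michael addition on the face remote from the phenyl group of the auxiliary, which should set the quaternary C5 centre at the methyl-bearing α-carbon, and dilute acetic acid then hydrolyses the imine while sparing the dioxolane.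

**Step 2**
Reactants: 6 (7R)-7-methyl-7-(3-oxobutyl)-1,4-dioxaspiro[4.5]decan-8-one
Product: 8 (4aR)-6,6-ethylenedioxy-4a-methyl-4,4a,5,6,7,8-hexahydronaphthalen-2(3H)-one (route numbering: enone C8(=O)–C4=C3 with C5 methyl and C10 dioxolane), via cis-ketol 7 (not isolated)
Conditions: NaOMe (cat.), MeOH, 60 °C
Reagents that add atoms: none
Why: Intramolecular aldol condensation, the ring-closing half of a Robinson annulation, should form ring A through the cis-ketol and dehydrate it to the conjugated enone without touching the quaternary centre.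

**Step 3**
Reactants: 8 decalin enone
Product: 9 3β,4β-epoxy-5β-methyldecalin-8-one 10-ethylene ketal (epoxide cis to the C5 methyl)
Conditions: 30% H2O2, NaOH (cat.), MeOH, 0 °C to rt
Reagents that add atoms: hydrogen peroxide, OO
Why: Weitz–Scheffer epoxidation, in which hydroperoxide adds to C3 along the axial trajectory on the face of the angular methyl group (the usual outcome for this enone class), should place the epoxide oxygen β at C3 and C4.

**Step 4**
Reactants: 9 3β,4β-epoxy ketone; 10 isopropylmagnesium chloride
Product: 11 3β,4β-epoxy-8α-isopropyl-5β-methyldecalin-8β-ol 10-ethylene ketal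
Conditions: 10 premixed with anhydrous CeCl3, THF, −78 °C; then aq NH4Cl
Reagents that add atoms: none
Why: 1,2-Addition of the organocerium reagent to the α,β-epoxy ketone should occur anti to the epoxide oxygen, placing isopropyl α and the new tertiary C8 hydroxyl β (cis to the epoxide and to the C5 methyl), while CeCl3 suppresses enolisation and β-hydride transfer.

**Step 5**
Reactants: 11 epoxy alcohol
Product: 12 8-O-triethylsilyl ether of 11
Conditions: Et3SiOTf, 2,6-lutidine, CH2Cl2, −78 to 0 °C
Reagents that add atoms: triethylsilyl triflate, CC[Si](CC)(CC)OS(=O)(=O)C(F)(F)F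
Why: Silyl triflate silylation of the only hydroxyl gives a tertiary triethylsilyl ether that should withstand amide base, peroxide, hydride and alkoxide, cannot act as a donor in the later shift and is removable with fluoride.

**Step 6**
Reactants: 12 silylated 3β,4β-epoxide
Product: 13 8α-isopropyl-5β-methyl-8β-(triethylsilyloxy)decal-2-en-4β-ol 10-ethylene ketal (alkene C2=C3)
Conditions: Et2AlTMP (from 2,2,6,6-tetramethylpiperidine, n-BuLi, Et2AlCl), toluene, 0 °C
Reagents that add atoms: none
Why: Aluminium amide-promoted syn β-elimination of a trisubstituted epoxide to an allylic alcohol has only C2–H available (C5 and C8 are quaternary), so the C3–O bond should open to the C2=C3 alkene and leave C4–OH β with its configuration untouched.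

**Step 7**
Reactants: 13 allylic alcohol
Product: 14 2β,3β-epoxy-8α-isopropyl-5β-methyl-8β-(triethylsilyloxy)decalin-4β-ol 10-ethylene ketal
Conditions: VO(acac)2 (cat.), t-BuOOH, CH2Cl2, 0 °C to rt
Reagents that add atoms: tert-butyl hydroperoxide, CC(C)(C)OO
Why: Vanadium-catalysed hydroxyl-directed epoxidation transfers oxygen to the alkene face syn to the allylic C4 hydroxyl, which should place the new C3–O bond β, cis to the C5 methyl, against the steric bias of that group.

**Step 8**
Reactants: 14 2β,3β-epoxy alcohol
Product: 15 cis-fused 8α-isopropyl-5β-methyl-8β-(triethylsilyloxy)decalin-3β,4β-diol 10-ethylene ketal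
Conditions: LiAlH4, THF, 0 to 50 °C; aq NaOH work-up
Reagents that add atoms: none
Why: Hydride should open the trisubstituted 2,3-epoxy alcohol by SN2 attack at the less substituted C2, leaving the tertiary C3 hydroxyl β and thus the cis-fused 3β,4β-diol.

**Step 9**
Reactants: 15 cis-decalin-3β,4β-diol
Product: 16 cis-fused 3β-hydroxy-4β-mesyloxy-8α-isopropyl-5β-methyl-8β-(triethylsilyloxy)decalin 10-ethylene ketal
Conditions: MsCl, Et3N, DMAP (cat.), CH2Cl2, 0 °C
Reagents that add atoms: methanesulfonyl chloride, CS(=O)(=O)Cl
Why: Sulfene-type mesylation should take the only secondary hydroxyl, the tertiary C3 hydroxyl being inert under these conditions.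

**Step 10**
Reactants: 16 cis-decalin diol monomesylate
Product: 18 trans-fused hydroazulen-3-one (4α-H; 5β-methyl; 8α-isopropyl; 8β-triethylsilyloxy; 10-ethylene ketal), via potassium alkoxide 17 (not isolated)
Conditions: KOtBu (1.05 equiv), THF/t-BuOH, 0 °C to rt; then aq NH4Cl
Reagents that add atoms: none
Why: tert-Butoxide deprotonates the free tertiary C3 hydroxyl, and in the favoured chair–chair conformer (isopropyl and mesylate equatorial on ring A, O3 and O8 axial) the C3–C5 σ-bond is antiperiplanar to the C4–OMs bond, so C5 migrates from C3 to C4 as the alkoxide becomes the C3 carbonyl and mesylate departs. This is a base-induced semipinacol (pinacol-type) rearrangement of a vicinal diol monosulfonate, the classical entry from decalins to hydroazulenes. No ring is closed by cyclisation: the single 1,2-alkyl shift contracts ring A to the cyclopentane C4–C5–C6–C7–C8 and expands ring B to the cycloheptanone C1–C2–C3–C4–C5–C9–C10. The new stereocentre C4 forms with inversion at the mesylate carbon and retention at the migrating C5, so the β-mesylate should give H4 α, trans to the C5 methyl (stereospecific, substrate-controlled). The step needs migration of C5 and not of C7, which is also antiperiplanar: only O3 can become an alkoxide because O8 is silylated, which also blocks retro-aldol cleavage of the product; epoxide closure is impossible for the cis arrangement, E2 elimination has no β-hydrogen (C3 and C8 are fully substituted), and one equivalent of base at 0 °C limits enolisation at C4.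

**Step 11**
Reactants: 18 silylated hydroazulenone
Product: 19 trans-fused 8β-hydroxy-8α-isopropyl-5β-methylhydroazulen-3-one 10-ethylene ketal
Conditions: HF·pyridine, pyridine, THF, 0 °C to rt
Reagents that add atoms: none
Why: Buffered HF·pyridine cleaves the tertiary silyl ether without base, so the tertiary β-hydroxy ketone is not exposed to retro-aldol conditions and the dioxolane should survive.

**Step 12**
Reactants: 19 β-hydroxy ketone
Product: 20 trans-fused 8α-isopropyl-5β-methylhydroazulene-3α,8β-diol 10-ethylene ketal
Conditions: Me4NBH(OAc)3, MeCN/AcOH, −30 °C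
Reagents that add atoms: none
Why: In this Evans–Saksena reduction the C8 hydroxyl exchanges onto boron and delivers hydride intramolecularly to the β face of the C3 carbonyl, which should give the 1,3-anti diol with C3–OH α.

**Step 13**
Reactants: 21 vanillic acid
Product: 23 4-(tert-butyldimethylsilyloxy)-3-methoxybenzoic acid, via bis-silyl derivative 22 (not isolated)
Conditions: t-BuMe2SiCl (2.5 equiv), imidazole, DMF, rt; then AcOH/THF/H2O, rt
Reagents that add atoms: tert-butyldimethylsilyl chloride, CC(C)(C)[Si](C)(C)Cl
Why: Silylation of phenol and carboxylic acid followed by selective solvolysis of the labile silyl ester should leave the aryl silyl ether and free the acid for coupling.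

**Step 14**
Reactants: 20 3α,8β-diol; 23 4-(tert-butyldimethylsilyloxy)-3-methoxybenzoic acid
Product: 24 3α-O-[4-(tert-butyldimethylsilyloxy)-3-methoxybenzoyl] ester of 20
Conditions: EDC·HCl, DMAP, CH2Cl2, 0 °C to rt
Reagents that add atoms: none
Why: Steglich esterification should acylate the secondary C3 hydroxyl selectively, the tertiary C8 hydroxyl next to isopropyl being unreactive toward the acylpyridinium intermediate.

**Step 15**
Reactants: 24 ester ketal
Product: 25 10-ketone of 24 (trans-fused hydroazulen-10-one with 3α-aroyloxy and 8β-OH)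
Conditions: pyridinium p-toluenesulfonate, acetone/H2O, 50 °C
Reagents that add atoms: water, O
Why: Mild acid-catalysed hydrolysis of the dioxolane releases the C10 ketone, and aryl silyl ether, ester and tertiary alcohol should tolerate pyridinium tosylate.

**Step 16**
Reactants: 25 C10 ketone
Product: 27 1-methylene-10-ketone (exocyclic enone C10(=O)–C1(=CH2)), via Mannich base 26 (not isolated)
Conditions: (CH2O)n, N-methylanilinium trifluoroacetate, THF, 65 °C
Reagents that add atoms: paraformaldehyde (formaldehyde), C=O
Why: In this Mannich α-methylenation the iminium ion from formaldehyde and N-methylaniline should react with the enol on the C1 side (C9 is neopentyl, next to quaternary C5), and the Mannich base loses the amine in situ to give the exocyclic enone; the acyloxy group is γ to the ketone and cannot be eliminated.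

**Step 17**
Reactants: 27 α-methylene ketone
Product: 28 10α-hydroxy (10S) allylic alcohol with aryl silyl ether still in place
Conditions: (R)-Me-CBS oxazaborolidine [(R)-1-methyl-3,3-diphenyltetrahydro-1H,3H-pyrrolo[1,2-c][1,3,2]oxazaborole, 20 mol%], BH3·SMe2, THF, −30 °C; then MeOH
Reagents that add atoms: none
Why: Corey–Bakshi–Shibata reduction is 1,2-selective for enones, and with the α-methylene flank (C1) as the large and the C9 methylene as the small substituent the (R)-catalyst should deliver hydride to the β face of C10, giving the 10α (S) alcohol by reagent control.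

**Step 18**
Reactants: 28 silyl-protected allylic alcohol
Product: 29 target, 3α-O-vanilloyl-1-methylene-hydroazulene-8β,10α-diol (CNP0330487.1)
Conditions: Bu4NF, AcOH, THF, 0 °C
Reagents that add atoms: none
Why: Fluoride cleaves the aryl silyl ether rapidly at 0 °C, and acetic acid buffering should keep the ester and the allylic alcohol intact.

**Compound list**

1 | 7-methyl-1,4-dioxaspiro[4.5]decan-8-one (racemic) | CC1CC2(OCCO2)CCC1=O | starting material
2 | (R)-1-phenylethylamine | C[C@@H](N)c1ccccc1 | starting material
3 | methyl vinyl ketone | CC(=O)C=C | starting material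
4 | (R)-1-phenylethyl imine of 1 | CC1CC2(OCCO2)CCC1=N[C@H](C)c1ccccc1 | intermediate (not isolated)
5 | (R)-1-phenylethyl imine of diketone 6 (ring C=N) | C[C@@]1(CCC(C)=O)CC2(OCCO2)CCC1=N[C@H](C)c1ccccc1 | intermediate (not isolated)
6 | (7R)-7-methyl-7-(3-oxobutyl)-1,4-dioxaspiro[4.5]decan-8-one | C[C@@]1(CCC(C)=O)CC2(OCCO2)CCC1=O | intermediate
7 | cis-fused ketol (3β-hydroxy-5β-methyldecalin-8-one 10-ethylene ketal) | C[C@@]12CC3(OCCO3)CC[C@]1(O)CC(=O)CC2 | intermediate (not isolated)
8 | (4aR)-6,6-ethylenedioxy-4a-methyl-4,4a,5,6,7,8-hexahydronaphthalen-2(3H)-one | C[C@@]12CC3(OCCO3)CCC1=CC(=O)CC2 | intermediate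
9 | 3β,4β-epoxy-5β-methyldecalin-8-one 10-ethylene ketal | C[C@@]12CC3(OCCO3)CC[C@@]14O[C@H]4C(=O)CC2 | intermediate
10 | isopropylmagnesium chloride | CC(C)[Mg]Cl | starting material
11 | 3β,4β-epoxy-8α-isopropyl-5β-methyldecalin-8β-ol 10-ethylene ketal | C[C@@]12CC3(OCCO3)CC[C@@]14O[C@H]4[C@](O)(C(C)C)CC2 | intermediate
12 | 8-O-triethylsilyl ether of 11 | C[C@@]12CC3(OCCO3)CC[C@@]14O[C@H]4[C@](O[Si](CC)(CC)CC)(C(C)C)CC2 | intermediate
13 | 8α-isopropyl-5β-methyl-8β-(triethylsilyloxy)decal-2-en-4β-ol 10-ethylene ketal | C[C@@]12CC3(OCCO3)CC=C1[C@@H](O)[C@](O[Si](CC)(CC)CC)(C(C)C)CC2 | intermediate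
14 | 2β,3β-epoxide of 13 | C[C@@]12CC3(OCCO3)C[C@H]4O[C@@]14[C@@H](O)[C@](O[Si](CC)(CC)CC)(C(C)C)CC2 | intermediate
15 | cis-fused 8α-isopropyl-5β-methyl-8β-(triethylsilyloxy)decalin-3β,4β-diol 10-ethylene ketal | C[C@@]12CC3(OCCO3)CC[C@]1(O)[C@@H](O)[C@](O[Si](CC)(CC)CC)(C(C)C)CC2 | intermediate
16 | 4-O-mesylate of 15 (3β-OH free) | C[C@@]12CC3(OCCO3)CC[C@]1(O)[C@@H](OS(C)(=O)=O)[C@](O[Si](CC)(CC)CC)(C(C)C)CC2 | intermediate
17 | potassium 3-alkoxide of 16 | [K+].C[C@@]12CC3(OCCO3)CC[C@]1([O-])[C@@H](OS(C)(=O)=O)[C@](O[Si](CC)(CC)CC)(C(C)C)CC2 | intermediate (not isolated)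
18 | trans-fused 8α-isopropyl-5β-methyl-8β-(triethylsilyloxy)hydroazulen-3-one 10-ethylene ketal (4α-H) | O=C1CCC2(OCCO2)C[C@@]3(C)CC[C@@](O[Si](CC)(CC)CC)(C(C)C)[C@H]13 | intermediate
19 | trans-fused 8β-hydroxy-8α-isopropyl-5β-methylhydroazulen-3-one 10-ethylene ketal | O=C1CCC2(OCCO2)C[C@@]3(C)CC[C@@](O)(C(C)C)[C@H]13 | intermediate
20 | trans-fused 8α-isopropyl-5β-methylhydroazulene-3α,8β-diol 10-ethylene ketal | O[C@H]1CCC2(OCCO2)C[C@@]3(C)CC[C@@](O)(C(C)C)[C@H]13 | intermediate
21 | vanillic acid | COc1cc(ccc1O)C(=O)O | starting material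
22 | tert-butyldimethylsilyl 4-(tert-butyldimethylsilyloxy)-3-methoxybenzoate | COc1cc(ccc1O[Si](C)(C)C(C)(C)C)C(=O)O[Si](C)(C)C(C)(C)C | intermediate (not isolated)
23 | 4-(tert-butyldimethylsilyloxy)-3-methoxybenzoic acid | COc1cc(ccc1O[Si](C)(C)C(C)(C)C)C(=O)O | intermediate
24 | 3α-O-[4-(tert-butyldimethylsilyloxy)-3-methoxybenzoyl] ester of 20 | COc1cc(ccc1O[Si](C)(C)C(C)(C)C)C(=O)O[C@H]1CCC2(OCCO2)C[C@@]3(C)CC[C@@](O)(C(C)C)[C@H]13 | intermediate
25 | 10-ketone of 24 | COc1cc(ccc1O[Si](C)(C)C(C)(C)C)C(=O)O[C@H]1CCC(=O)C[C@@]2(C)CC[C@@](O)(C(C)C)[C@H]12 | intermediate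
26 | 1-[(N-methylanilino)methyl] derivative of 25 (C1 configuration undefined) | COc1cc(ccc1O[Si](C)(C)C(C)(C)C)C(=O)O[C@H]1CC(CN(C)c2ccccc2)C(=O)C[C@@]3(C)CC[C@@](O)(C(C)C)[C@H]13 | intermediate (not isolated)
27 | 1-methylene-10-ketone | COc1cc(ccc1O[Si](C)(C)C(C)(C)C)C(=O)O[C@H]1CC(=C)C(=O)C[C@@]2(C)CC[C@@](O)(C(C)C)[C@H]12 | intermediate
28 | 1-methylene-10α-ol with aryl tert-butyldimethylsilyl ether | COc1cc(ccc1O[Si](C)(C)C(C)(C)C)C(=O)O[C@H]1CC(=C)[C@@H](O)C[C@@]2(C)CC[C@@](O)(C(C)C)[C@H]12 | intermediate
29 | CNP0330487.1 | COc1cc(ccc1O)C(=O)O[C@H]1CC(=C)[C@@H](O)C[C@@]2(C)CC[C@@](O)(C(C)C)[C@H]12 | target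

**Step count and risks**

Total steps: 18. Longest linear sequence: 17 steps (steps 1–12 and 14–18 from ketone 1; step 13 is the side branch).

Steps most likely to fail:

Step 17. Hydride may be delivered to the wrong face of the cycloheptenone if the substrate's own bias (approach anti to the C5 methyl) overrides the catalyst, so that the C10 epimer predominates. The fallback sets out from enone 27. A Luche reduction (NaBH4, CeCl3·7H2O, MeOH, −78 °C) should give the substrate-preferred 10β-alcohol F1. A Mitsunobu reaction (PPh3, DIAD, chloroacetic acid, toluene, 0 °C) should invert C10 to the 10α-chloroacetate F2. Thiourea with NaHCO3 in EtOH at rt should then remove the chloroacetyl group without touching the vanillate, and the route is rejoined at 28.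

Step 16. Under the warm acidic Mannich conditions regiocontrol may erode (reaction also at C9), and the exocyclic enone may migrate into the ring or dimerise before isolation. The fallback sets out from ketone 25. The kinetic enolate on the C1 side (LiN(SiMe3)2, 2.2 equiv, THF, −78 °C) is trapped with dimethyl(methylene)ammonium iodide to give the isolated 1-(dimethylaminomethyl) ketone F3. Quaternisation with MeI gives the methiodide F4, and elimination with aqueous NaHCO3 in CH2Cl2 at rt should give the enone, rejoining the route at 27.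

Step 4. The branched Grignard reagent may act as a base or as a hydride donor toward the hindered epoxy ketone (enolisation toward C7, or reduction to the secondary alcohol) instead of adding. The fallback sets out from epoxy ketone 9. Isopropenylmagnesium bromide with CeCl3 (THF, −78 °C), an sp2 nucleophile that is less basic and does not transfer hydride, should add anti to the epoxide to give the isopropenyl carbinol F5. Hydrogenation of the 1,1-disubstituted alkene (H2, RhCl(PPh3)3, benzene, rt) leaves the epoxide intact and rejoins the route at 11.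

**Further compounds**

F1 | step 17 | 10β-epimer of 28 | COc1cc(ccc1O[Si](C)(C)C(C)(C)C)C(=O)O[C@H]1CC(=C)[C@H](O)C[C@@]2(C)CC[C@@](O)(C(C)C)[C@H]12
F2 | step 17 | 10α-chloroacetate of 28 | COc1cc(ccc1O[Si](C)(C)C(C)(C)C)C(=O)O[C@H]1CC(=C)[C@@H](OC(=O)CCl)C[C@@]2(C)CC[C@@](O)(C(C)C)[C@H]12
F3 | step 16 | 1-(dimethylaminomethyl) derivative of 25 (C1 configuration undefined) | COc1cc(ccc1O[Si](C)(C)C(C)(C)C)C(=O)O[C@H]1CC(CN(C)C)C(=O)C[C@@]2(C)CC[C@@](O)(C(C)C)[C@H]12
F4 | step 16 | methiodide of F3 | COc1cc(ccc1O[Si](C)(C)C(C)(C)C)C(=O)O[C@H]1CC(C[N+](C)(C)C)C(=O)C[C@@]2(C)CC[C@@](O)(C(C)C)[C@H]12.[I-]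
F5 | step 4 | 3β,4β-epoxy-8α-isopropenyl-5β-methyldecalin-8β-ol 10-ethylene ketal | C[C@@]12CC3(OCCO3)CC[C@@]14O[C@H]4[C@](O)(C(C)=C)CC2
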